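**Retrosynthetic overview**
1. Feature: in ring A (C3a, C4, C5, C6, C7, C7a) the pair C6(H)–C7(OMe) has the pattern of a ketene acetal that has lost one alcohol. The other four carbons, C7a=C3a–C4=C5(alkyl), are the diene of a 2-pyranone annulated to the furan ring across C3a–C7a.
2. End game: both hydroxyl groups come from benzyl ethers and the C3 formyl group from a Vilsmeier–Haack reaction, which leads back to a 2-aryl-5-alkyl-7-methoxybenzofuran.
3. Key disconnection: C5–C6 and C7–C7a, back to a 2-aryl-5-alkyl-7H-furo[2,3-c]pyran-7-one and 1,1-dimethoxyethene ([4+2], then loss of CO2 and of methanol).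
4. The pyranone comes from 6-endo-dig lactonisation of a 3-alkynylfuran-2-carboxylic acid. The alkyne is attached by Sonogashira coupling at C3–I, the iodine by ester-directed magnesiation, and the aryl group by Suzuki–Miyaura coupling at C5 of a 2-furoate.
5. Ring order: furan (purchased), pyranone (step 6, sacrificed later), ring A (step 7).

Key step: step 7

Assumption: methyl 5-bromofuran-2-carboxylate, (4-benzyloxy-3-methoxyphenyl)boronic acid, pent-4-yn-1-ol and 1,1-dimethoxyethene are taken as catalogue compounds. The target is achiral, so no stereocentre has to be set.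

**Step 1**
Reactants: 1 methyl 5-bromofuran-2-carboxylate; 2 (4-benzyloxy-3-methoxyphenyl)boronic acid
Product: 3 methyl 5-(4-benzyloxy-3-methoxyphenyl)furan-2-carboxylate
Conditions: Pd(PPh3)4 (3 mol %), Na2CO3 (2 equiv), DME/H2O 4:1, 80 °C
Reagents that add atoms: none
Why: Suzuki–Miyaura coupling of an activated 2-bromofuran, run while the furan carries only this one carbon–halogen bond, so that no second halide competes for zerovalent palladium.

**Step 2**
Reactants: 3 methyl 5-(4-benzyloxy-3-methoxyphenyl)furan-2-carboxylate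
Product: 5 methyl 5-(4-benzyloxy-3-methoxyphenyl)-3-iodofuran-2-carboxylate, via 3-furylmagnesium chloride 4 (not isolated)
Conditions: TMPMgCl·LiCl (1.2 equiv), THF, –40 °C; then I2 (1.3 equiv), –40 °C to rt
Reagents that add atoms: iodine, II
Why: Ester-directed magnesiation with a hindered amide base followed by iodinolysis; with C5 blocked the carbonyl-bound base should remove the C3 proton next to the ester, and the magnesium species should tolerate its own ester at this temperature.

**Step 3**
Reactants: 6 pent-4-yn-1-ol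
Product: 8 5-benzyloxypent-1-yne, via sodium alkoxide 7 (not isolated)
Conditions: NaH (1.1 equiv), THF/DMF, 0 °C; then BnBr (1.05 equiv), Bu4NI (5 mol %), 0 °C to rt
Reagents that add atoms: benzyl bromide, BrCc1ccccc1
Why: Williamson ether synthesis in which only the hydroxyl proton is removed; benzyl is chosen because it survives hydroxide, AgOTf, 160 °C and the Vilsmeier–Haack reagent, whereas chloroiminium salts turn a primary silyl ether into a formate.

**Step 4**
Reactants: 5 methyl 5-(4-benzyloxy-3-methoxyphenyl)-3-iodofuran-2-carboxylate; 8 5-benzyloxypent-1-yne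
Product: 9 methyl 5-(4-benzyloxy-3-methoxyphenyl)-3-[5-(benzyloxy)pent-1-yn-1-yl]furan-2-carboxylate
Conditions: PdCl2(PPh3)2 (3 mol %), CuI (5 mol %), Et3N (3 equiv), THF, rt to 45 °C
Reagents that add atoms: none
Why: Sonogashira coupling of an electron-poor heteroaryl iodide ortho to an ester, which should undergo oxidative addition near room temperature while ester and benzyl ethers stay untouched.

**Step 5**
Reactants: 9 methyl 5-(4-benzyloxy-3-methoxyphenyl)-3-[5-(benzyloxy)pent-1-yn-1-yl]furan-2-carboxylate
Product: 11 5-(4-benzyloxy-3-methoxyphenyl)-3-[5-(benzyloxy)pent-1-yn-1-yl]furan-2-carboxylic acid, via lithium carboxylate 10 (not isolated)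
Conditions: LiOH·H2O (3 equiv), THF/MeOH/H2O, rt; then 1 M HCl to pH 3, 0 °C
Reagents that add atoms: lithium hydroxide, [Li+].[OH-]
Why: Ordinary saponification of a methyl ester by acyl–oxygen cleavage; the internal alkyne and both benzyl ethers are inert to hydroxide at room temperature.

**Step 6**
Reactants: 11 5-(4-benzyloxy-3-methoxyphenyl)-3-[5-(benzyloxy)pent-1-yn-1-yl]furan-2-carboxylic acid
Product: 12 2-(4-benzyloxy-3-methoxyphenyl)-5-[3-(benzyloxy)propyl]-7H-furo[2,3-c]pyran-7-one
Conditions: AgOTf (10 mol %), CH2Cl2, rt, dark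
Reagents that add atoms: none
Why: Silver-catalysed cycloisomerisation of an ortho-alkynyl heteroaryl carboxylic acid; the wide exocyclic angles of the five-membered furan keep the carboxyl oxygen away from the proximal alkyne carbon, so 6-endo-dig closure should win over 5-exo-dig, and any attack of the ether oxygen is reversible.

**Step 7**
Reactants: 12 2-(4-benzyloxy-3-methoxyphenyl)-5-[3-(benzyloxy)propyl]-7H-furo[2,3-c]pyran-7-one; 13 1,1-dimethoxyethene
Product: 16 2-(4-benzyloxy-3-methoxyphenyl)-5-[3-(benzyloxy)propyl]-7-methoxybenzofuran, via bridged lactone 14 (not isolated), via 7,7-dimethoxy-6,7-dihydrobenzofuran 15 (not isolated)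
Conditions: 13 (20 equiv), iPr2NEt (0.2 equiv), mesitylene, sealed tube, 160 °C
Reagents that add atoms: none
Why: Proposed new method: the electron-rich CH2 carbon of 13 should bond to C5 of 12, the pyranone carbon next to the ring oxygen and the vinylogous acceptor terminus of the lactone (C7=O, C7a=C3a, C4=C5), while the acetal carbon bonds to C7a, in an asynchronous inverse-electron-demand [4+2] addition that gives the carboxylate-bridged adduct 14; cycloreversion with loss of CO2 re-forms the furan in 15, and 1,2-elimination of methanol across C6–C7 makes ring A aromatic. The closest known reaction types are the Diels–Alder/CO2-loss/alcohol-loss benzannulation of monocyclic, acceptor-substituted 2-pyranones with ketene acetals and the extra-annular Diels–Alder reactions of 3-vinylfurans, which show that a furan C2–C3 bond can act as half of a diene; a 2-pyranone fused to a furan across this bond has not been used as the diene. Ring A is closed by an intermolecular [4+2] cycloaddition that makes C5–C6 and C7–C7a in one operation, and both later losses are irreversible, so even an unfavourable first equilibrium should be drained towards 16. The two bridgehead stereocentres of 14 (C5 and C7a) are tied to each other by the bicycle, arise as a racemate and disappear with CO2, so nothing has to be controlled. The selectivity that matters is regiochemical (methoxy at C7, hydrogen at C6) and is secured by the polarity of the substrate: C5 is an acceptor position, whereas C7a is alpha to the carbonyl, carries the donor O1 and can only take the cationic acetal carbon. The cost is the transient loss of furan conjugation and the donor effect of O1 and of the aryl group on the diene, which is why a large excess of 13, 160 °C and an amine buffer against acid-induced oligomerisation of 13 are specified.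

**Step 8**
Reactants: 16 2-(4-benzyloxy-3-methoxyphenyl)-5-[3-(benzyloxy)propyl]-7-methoxybenzofuran
Product: 18 2-(4-benzyloxy-3-methoxyphenyl)-5-[3-(benzyloxy)propyl]-7-methoxybenzofuran-3-carbaldehyde, via C3 iminium salt 17 (not isolated)
Conditions: POCl3 (3 equiv), DMF, 0 °C to 70 °C; then aq NaOAc, rt
Reagents that add atoms: N,N-dimethylformamide, CN(C)C=O; water, O
Why: Vilsmeier–Haack formylation; C3 is the beta carbon of the benzofuran enol ether and is further activated by the donor aryl group at C2, so it should react ahead of C4, C6 and the pendant arenes, and benzyl ethers tolerate the reagent.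

**Step 9**
Reactants: 18 2-(4-benzyloxy-3-methoxyphenyl)-5-[3-(benzyloxy)propyl]-7-methoxybenzofuran-3-carbaldehyde
Product: 19 2-(4-hydroxy-3-methoxyphenyl)-5-(3-hydroxypropyl)-7-methoxybenzofuran-3-carbaldehyde (target)
Conditions: H2 (1 atm), 10% Pd/C, EtOAc/EtOH 1:1, rt, stopped when both benzyl ethers are consumed
Reagents that add atoms: none
Why: Catalytic hydrogenolysis of the aryl and the alkyl benzyl ether in one operation; the formyl group is a vinylogous ester (O1–C2=C3–CH=O) and the C2=C3 bond is tetrasubstituted, so both should be reduced more slowly than the benzylic C–O bonds are cleaved.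

**Compound list**
1 | methyl 5-bromofuran-2-carboxylate | COC(=O)c1ccc(Br)o1 | starting material
2 | (4-benzyloxy-3-methoxyphenyl)boronic acid | COc1cc(B(O)O)ccc1OCc1ccccc1 | starting material
3 | methyl 5-(4-benzyloxy-3-methoxyphenyl)furan-2-carboxylate | COC(=O)c1ccc(-c2ccc(OCc3ccccc3)c(OC)c2)o1 | intermediate
4 | [5-(4-benzyloxy-3-methoxyphenyl)-2-(methoxycarbonyl)furan-3-yl]magnesium chloride (LiCl complex, not isolated) | COC(=O)c1oc(-c2ccc(OCc3ccccc3)c(OC)c2)cc1[Mg]Cl | intermediate
5 | methyl 5-(4-benzyloxy-3-methoxyphenyl)-3-iodofuran-2-carboxylate | COC(=O)c1oc(-c2ccc(OCc3ccccc3)c(OC)c2)cc1I | intermediate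
6 | pent-4-yn-1-ol | C#CCCCO | starting material
7 | sodium pent-4-yn-1-olate (not isolated) | C#CCCC[O-].[Na+] | intermediate
8 | 5-benzyloxypent-1-yne, [(pent-4-yn-1-yloxy)methyl]benzene | C#CCCCOCc1ccccc1 | intermediate
9 | methyl 5-(4-benzyloxy-3-methoxyphenyl)-3-[5-(benzyloxy)pent-1-yn-1-yl]furan-2-carboxylate | COC(=O)c1oc(-c2ccc(OCc3ccccc3)c(OC)c2)cc1C#CCCCOCc1ccccc1 | intermediate
10 | lithium 5-(4-benzyloxy-3-methoxyphenyl)-3-[5-(benzyloxy)pent-1-yn-1-yl]furan-2-carboxylate (not isolated) | [Li+].[O-]C(=O)c1oc(-c2ccc(OCc3ccccc3)c(OC)c2)cc1C#CCCCOCc1ccccc1 | intermediate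
11 | 5-(4-benzyloxy-3-methoxyphenyl)-3-[5-(benzyloxy)pent-1-yn-1-yl]furan-2-carboxylic acid | OC(=O)c1oc(-c2ccc(OCc3ccccc3)c(OC)c2)cc1C#CCCCOCc1ccccc1 | intermediate
12 | 2-(4-benzyloxy-3-methoxyphenyl)-5-[3-(benzyloxy)propyl]-7H-furo[2,3-c]pyran-7-one | O=C1OC(CCCOCc2ccccc2)=CC2=C1OC(c1ccc(OCc3ccccc3)c(OC)c1)=C2 | intermediate
13 | 1,1-dimethoxyethene | C=C(OC)OC | starting material
14 | [4+2] adduct of 12 and 13: C(=O)–O bridge between C7a and C5, C3a=C4 double bond, C(OMe)2 on C7a, CH2 on C5 (racemic, one enantiomer drawn, not isolated) | O=C1O[C@]2(CCCOCc3ccccc3)C=C4C=C(c3ccc(OCc5ccccc5)c(OC)c3)O[C@]14C(OC)(OC)C2 | intermediate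
15 | 2-(4-benzyloxy-3-methoxyphenyl)-5-[3-(benzyloxy)propyl]-7,7-dimethoxy-6,7-dihydrobenzofuran (not isolated) | COC1(OC)CC(CCCOCc2ccccc2)=Cc2cc(-c3ccc(OCc4ccccc4)c(OC)c3)oc21 | intermediate
16 | 2-(4-benzyloxy-3-methoxyphenyl)-5-[3-(benzyloxy)propyl]-7-methoxybenzofuran | COc1cc(CCCOCc2ccccc2)cc2cc(-c3ccc(OCc4ccccc4)c(OC)c3)oc12 | intermediate
17 | N-({2-(4-benzyloxy-3-methoxyphenyl)-5-[3-(benzyloxy)propyl]-7-methoxybenzofuran-3-yl}methylidene)-N-methylmethanaminium dichlorophosphate (not isolated) | COc1cc(CCCOCc2ccccc2)cc2c(C=[N+](C)C)c(-c3ccc(OCc4ccccc4)c(OC)c3)oc12.[O-]P(=O)(Cl)Cl | intermediate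
18 | 2-(4-benzyloxy-3-methoxyphenyl)-5-[3-(benzyloxy)propyl]-7-methoxybenzofuran-3-carbaldehyde | COc1cc(CCCOCc2ccccc2)cc2c(C=O)c(-c3ccc(OCc4ccccc4)c(OC)c3)oc12 | intermediate
19 | 2-(4-hydroxy-3-methoxyphenyl)-5-(3-hydroxypropyl)-7-methoxybenzofuran-3-carbaldehyde | COc1cc(-c2oc3c(OC)cc(CCCO)cc3c2C=O)ccc1O | target

**Total step count:** 9
**Longest linear sequence:** 8 (steps 1, 2, 4, 5, 6, 7, 8, 9)

**Steps most likely to fail**

**1. Step 7.**
- What may go wrong: the cycloaddition may not start. Using the furan C3a=C7a bond as half of the diene costs furan conjugation in the transition state. O1 and the electron-rich aryl group also weaken the acceptor character of the pyranone. Thermal decay or oligomerisation of the ketene acetal may therefore outrun the addition.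
- Fallback (known chemistry): it sets out from 9 and comes back at 16.
  - Ester 9 is treated with MeNH(OMe)·HCl and iPrMgCl (THF, –20 °C) to give the N-methoxy-N-methylamide F1.
  - MeMgBr (THF, 0 °C) converts this into the 2-acetyl-3-alkynylfuran F2.
  - KN(SiMe3)2 (toluene/THF, –78 °C to rt) then closes ring A. This is the known base-induced 6-endo-dig carbocyclisation of ortho-alkynylaryl methyl ketones, which gives 3-substituted 1-naphthol-type phenols. Here it should give the 7-hydroxybenzofuran F3.
  - MeI and K2CO3 in acetone give 16.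
  - In this variant C7 is the former ester carbon and C6 the acetyl methyl carbon.

**2. Step 9.**
- What may go wrong: reduction of the formyl group may compete with the slower hydrogenolysis of the aliphatic benzyl ether.
- Fallback: it sets out from 16 and comes back at 19, and removes the benzyl groups before the aldehyde exists.
  - Hydrogenolysis of 16 (H2, Pd/C, EtOH) gives the phenol-alcohol F4.
  - Ac2O in pyridine gives the diacetate F5.
  - POCl3/DMF formylates C3 through the iminium salt F6 to give the formyl diacetate F7.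
  - K2CO3 in MeOH at rt cleaves both acetates to give 19.

**3. Step 2.**
- What may go wrong: deprotonation may be incomplete or misdirected (C4 in place of C3), and the magnesiated ester may condense with itself.
- Fallback: it sets out from 2 and comes back at 9, and carries the C3 halogen in from the start instead of installing it by metalation.
  - Commercial methyl 3-bromofuran-2-carboxylate (COC(=O)c1occc1Br) is brominated at its free alpha position (Br2, CHCl3, 50 °C) to give methyl 3,5-dibromofuran-2-carboxylate F8.
  - Site-selective Suzuki–Miyaura coupling with one equivalent of 2 at the more reactive alpha C5–Br bond (Pd(PPh3)4, Na2CO3, DME/H2O, 60 °C) gives methyl 5-(4-benzyloxy-3-methoxyphenyl)-3-bromofuran-2-carboxylate F9.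
  - Sonogashira coupling of this bromide with 8 (PdCl2(PPh3)2, CuI, Et3N, DMF, 70 °C) gives 9.

**Further compounds**
F1 | step 7 | 5-(4-benzyloxy-3-methoxyphenyl)-3-[5-(benzyloxy)pent-1-yn-1-yl]-N-methoxy-N-methylfuran-2-carboxamide | CON(C)C(=O)c1oc(-c2ccc(OCc3ccccc3)c(OC)c2)cc1C#CCCCOCc1ccccc1
F2 | step 7 | 1-{5-(4-benzyloxy-3-methoxyphenyl)-3-[5-(benzyloxy)pent-1-yn-1-yl]furan-2-yl}ethan-1-one | CC(=O)c1oc(-c2ccc(OCc3ccccc3)c(OC)c2)cc1C#CCCCOCc1ccccc1
F3 | step 7 | 2-(4-benzyloxy-3-methoxyphenyl)-5-[3-(benzyloxy)propyl]benzofuran-7-ol | Oc1cc(CCCOCc2ccccc2)cc2cc(-c3ccc(OCc4ccccc4)c(OC)c3)oc12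
F4 | step 9 | 4-[5-(3-hydroxypropyl)-7-methoxybenzofuran-2-yl]-2-methoxyphenol | COc1cc(-c2cc3cc(CCCO)cc(OC)c3o2)ccc1O
F5 | step 9 | 3-[2-(4-acetoxy-3-methoxyphenyl)-7-methoxybenzofuran-5-yl]propyl acetate | COc1cc(-c2cc3cc(CCCOC(C)=O)cc(OC)c3o2)ccc1OC(C)=O
F6 | step 9 | C3 dimethyliminium dichlorophosphate of F5 (not isolated) | COc1cc(-c2oc3c(OC)cc(CCCOC(C)=O)cc3c2C=[N+](C)C)ccc1OC(C)=O.[O-]P(=O)(Cl)Cl
F7 | step 9 | 3-[2-(4-acetoxy-3-methoxyphenyl)-3-formyl-7-methoxybenzofuran-5-yl]propyl acetate | COc1cc(-c2oc3c(OC)cc(CCCOC(C)=O)cc3c2C=O)ccc1OC(C)=O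
F8 | step 2 | methyl 3,5-dibromofuran-2-carboxylate | COC(=O)c1oc(Br)cc1Br
F9 | step 2 | methyl 5-(4-benzyloxy-3-methoxyphenyl)-3-bromofuran-2-carboxylate | COC(=O)c1oc(-c2ccc(OCc3ccccc3)c(OC)c2)cc1Br
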